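**Retrosynthetic overview**
1. Target 14 ← bis-silyl ether 13 by global desilylation.
2. 13 ← alkynyl pyridazinyl ether 11 by intramolecular inverse-electron-demand Diels–Alder reaction and loss of N2. Benzene ring B and the dihydrofuran ring form together here; ring A is bought.
3. 11 ← secondary alcohol 6 + chloropyridazine 9 (SNAr, C7–O bond untouched).
4. 6 ← aldehyde 1 + enyne 2 + B2pin2 3 (copper-catalysed borylative propargylation sets C7 and C8). 9 ← dichloropyridazine 7 + alkenylboronate 8.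

Assumption: 2, 7 and 8 are bought as catalogue chemicals.
Assumption: in step 1 the sense of induction is assigned by analogy. The Ph-BPE antipode that gives the (1R,2S) diol is meant; both antipodes are sold.

**Step 1**
Reactants: 1 3,4,5-trimethoxybenzaldehyde; 2 (but-3-en-1-yn-1-yl)trimethylsilane; 3 bis(pinacolato)diboron
Product: 5 (1R,2S)-1-(3,4,5-trimethoxyphenyl)-2-[(trimethylsilyl)ethynyl]propane-1,3-diol, via bis-boryl adduct 4 (not isolated)
Conditions: CuCl (5 mol %), Ph-BPE (6 mol %), NaOtBu (20 mol %), THF, 22 °C, 8 h; then NaBO3·4H2O, THF/H2O, 0 °C to rt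
Reagents that add atoms: sodium perborate tetrahydrate NaBO3·4H2O, [Na+].[Na+].O[B-]1(O)OO[B-](O)(O)OO1 (oxygen of the primary hydroxyl)
Why: Copper-catalysed three-component borylative propargylation: Cu–B(pin) adds to the vinyl group of 2, the propargyl copper shifts to the allenyl copper, and this adds to the Re face of 1 through a closed six-membered SE2' transition state that gives the anti (OH/CH2B) adduct, so the chiral bisphosphine sets 1R and 2S together before C–B oxidation.

**Step 2**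
Reactants: 5 (1R,2S)-1-(3,4,5-trimethoxyphenyl)-2-[(trimethylsilyl)ethynyl]propane-1,3-diol
Product: 6 (1R,2S)-3-[(triisopropylsilyl)oxy]-1-(3,4,5-trimethoxyphenyl)-2-[(trimethylsilyl)ethynyl]propan-1-ol
Conditions: iPr3SiCl (1.05 equiv), imidazole, DMF, 0 °C
Reagents that add atoms: chlorotriisopropylsilane, CC(C)[Si](Cl)(C(C)C)C(C)C
Why: Selective silylation of the primary over the hindered secondary benzylic hydroxyl; the triisopropylsilyl group is chosen because it resists O-to-O migration under the basic conditions of step 4.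

**Step 3**
Reactants: 7 3,6-dichloro-4-methoxypyridazine; 8 tert-butyl(dimethyl){[(2E)-3-(4,4,5,5-tetramethyl-1,3,2-dioxaborolan-2-yl)prop-2-en-1-yl]oxy}silane
Product: 9 6-[(1E)-3-{[tert-butyl(dimethyl)silyl]oxy}prop-1-en-1-yl]-3-chloro-4-methoxypyridazine
Conditions: Pd(PPh3)4 (5 mol %), 7 (1.2 equiv), 2 M aq. Na2CO3, 1,4-dioxane, 80 °C
Reagents that add atoms: none
Why: Suzuki–Miyaura coupling with retention of the E alkene; zerovalent palladium should insert into the C6–Cl bond, which is unhindered and not enriched by the methoxy group, whereas C3–Cl is ortho to it and receives its π-donation.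

**Step 4**
Reactants: 6 (1R,2S)-3-[(triisopropylsilyl)oxy]-1-(3,4,5-trimethoxyphenyl)-2-[(trimethylsilyl)ethynyl]propan-1-ol; 9 6-[(1E)-3-{[tert-butyl(dimethyl)silyl]oxy}prop-1-en-1-yl]-3-chloro-4-methoxypyridazine
Product: 11 3-{[(1R,2S)-2-ethynyl-3-[(triisopropylsilyl)oxy]-1-(3,4,5-trimethoxyphenyl)propyl]oxy}-6-[(1E)-3-{[tert-butyl(dimethyl)silyl]oxy}prop-1-en-1-yl]-4-methoxypyridazine, via trimethylsilyl alkyne ether 10 (not isolated)
Conditions: NaN(SiMe3)2 (1.05 equiv), THF, 0 to 60 °C; then MeOH, K2CO3 (0.2 equiv), rt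
Reagents that add atoms: none
Why: SNAr (addition–elimination) of the sodium alkoxide at the only C–Cl of the 1,2-diazine, alpha to ring nitrogen; the C7–O bond is not broken so both stereocentres are retained, the silyl cap keeps the alkyne from acting as a nucleophile, and methanolysis then frees the terminal alkyne.

**Step 5**
Reactants: 11 3-{[(1R,2S)-2-ethynyl-3-[(triisopropylsilyl)oxy]-1-(3,4,5-trimethoxyphenyl)propyl]oxy}-6-[(1E)-3-{[tert-butyl(dimethyl)silyl]oxy}prop-1-en-1-yl]-4-methoxypyridazine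
Product: 13 tert-butyl{[(2E)-3-[(2R,3S)-7-methoxy-3-{[(triisopropylsilyl)oxy]methyl}-2-(3,4,5-trimethoxyphenyl)-2,3-dihydro-1-benzofuran-5-yl]prop-2-en-1-yl]oxy}dimethylsilane, via diazabicyclooctatriene cycloadduct 12 (not isolated)
Conditions: degassed 1,3,5-triisopropylbenzene (0.01 M), BHT (0.1 equiv), 220 °C, sealed tube, 24 h
Reagents that add atoms: none
Why: Intramolecular inverse-electron-demand Diels–Alder reaction of the tethered alkyne across C3/C6 of the pyridazine, then retro-Diels–Alder loss of N2, a known route from 3-(but-3-ynyloxy)pyridazines to 2,3-dihydrobenzofurans; the three-atom tether fixes the regiochemistry (pyridazine C4-OMe becomes C7-OMe, C6 becomes C5), the dihydrofuran and benzene ring B form in one operation, and the spectator centres C7 (R) and C8 (S) emerge as the trans 2,3-disubstituted ring.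

**Step 6**
Reactants: 13 tert-butyl{[(2E)-3-[(2R,3S)-7-methoxy-3-{[(triisopropylsilyl)oxy]methyl}-2-(3,4,5-trimethoxyphenyl)-2,3-dihydro-1-benzofuran-5-yl]prop-2-en-1-yl]oxy}dimethylsilane
Product: 14 (2E)-3-[(2R,3S)-3-(hydroxymethyl)-7-methoxy-2-(3,4,5-trimethoxyphenyl)-2,3-dihydro-1-benzofuran-5-yl]prop-2-en-1-ol
Conditions: Bu4NF (3 equiv), THF, 0 °C to rt; aqueous work-up
Reagents that add atoms: none
Why: Fluoride-mediated cleavage of both silyl ethers under non-acidic conditions, which spares the cinnamyl alcohol and the benzylic ether and leaves both stereocentres untouched.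

**Compound list**
1 | 3,4,5-trimethoxybenzaldehyde | COc1cc(C=O)cc(OC)c1OC | starting material
2 | (but-3-en-1-yn-1-yl)trimethylsilane | C=CC#C[Si](C)(C)C | starting material
3 | bis(pinacolato)diboron | CC1(C)OB(OC1(C)C)B1OC(C)(C)C(C)(C)O1 | starting material
4 | trimethyl{(3R,4R)-4-[(4,4,5,5-tetramethyl-1,3,2-dioxaborolan-2-yl)oxy]-3-[(4,4,5,5-tetramethyl-1,3,2-dioxaborolan-2-yl)methyl]-4-(3,4,5-trimethoxyphenyl)but-1-yn-1-yl}silane (same spatial arrangement as 5; the descriptor at the boron-bearing carbon differs only through CIP ranking) | COc1cc([C@H](OB2OC(C)(C)C(C)(C)O2)[C@H](CB2OC(C)(C)C(C)(C)O2)C#C[Si](C)(C)C)cc(OC)c1OC | intermediate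
5 | (1R,2S)-1-(3,4,5-trimethoxyphenyl)-2-[(trimethylsilyl)ethynyl]propane-1,3-diol | COc1cc([C@H](O)[C@H](CO)C#C[Si](C)(C)C)cc(OC)c1OC | intermediate
6 | (1R,2S)-3-[(triisopropylsilyl)oxy]-1-(3,4,5-trimethoxyphenyl)-2-[(trimethylsilyl)ethynyl]propan-1-ol | COc1cc([C@H](O)[C@H](CO[Si](C(C)C)(C(C)C)C(C)C)C#C[Si](C)(C)C)cc(OC)c1OC | intermediate
7 | 3,6-dichloro-4-methoxypyridazine | COc1cc(Cl)nnc1Cl | starting material
8 | tert-butyl(dimethyl){[(2E)-3-(4,4,5,5-tetramethyl-1,3,2-dioxaborolan-2-yl)prop-2-en-1-yl]oxy}silane | CC(C)(C)[Si](C)(C)OC/C=C/B1OC(C)(C)C(C)(C)O1 | starting material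
9 | 6-[(1E)-3-{[tert-butyl(dimethyl)silyl]oxy}prop-1-en-1-yl]-3-chloro-4-methoxypyridazine | COc1cc(/C=C/CO[Si](C)(C)C(C)(C)C)nnc1Cl | intermediate
10 | 6-[(1E)-3-{[tert-butyl(dimethyl)silyl]oxy}prop-1-en-1-yl]-4-methoxy-3-{[(1R,2S)-3-[(triisopropylsilyl)oxy]-1-(3,4,5-trimethoxyphenyl)-2-[(trimethylsilyl)ethynyl]propyl]oxy}pyridazine | COc1cc([C@H](Oc2nnc(/C=C/CO[Si](C)(C)C(C)(C)C)cc2OC)[C@H](CO[Si](C(C)C)(C(C)C)C(C)C)C#C[Si](C)(C)C)cc(OC)c1OC | intermediate
11 | 3-{[(1R,2S)-2-ethynyl-3-[(triisopropylsilyl)oxy]-1-(3,4,5-trimethoxyphenyl)propyl]oxy}-6-[(1E)-3-{[tert-butyl(dimethyl)silyl]oxy}prop-1-en-1-yl]-4-methoxypyridazine | COc1cc([C@H](Oc2nnc(/C=C/CO[Si](C)(C)C(C)(C)C)cc2OC)[C@H](CO[Si](C(C)C)(C(C)C)C(C)C)C#C)cc(OC)c1OC | intermediate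
12 | [4+2] cycloadduct: 2,3-diazabicyclo[2.2.2]octa-2,5,7-triene bridging former pyridazine C3 and C6, fused to the new dihydrofuran (2R,3S at the furan carbons; either bridgehead diastereomer, both give 13) | COc1cc([C@@H]2OC34N=NC(/C=C/CO[Si](C)(C)C(C)(C)C)(C=C3OC)C=C4[C@H]2CO[Si](C(C)C)(C(C)C)C(C)C)cc(OC)c1OC | intermediate
13 | tert-butyl{[(2E)-3-[(2R,3S)-7-methoxy-3-{[(triisopropylsilyl)oxy]methyl}-2-(3,4,5-trimethoxyphenyl)-2,3-dihydro-1-benzofuran-5-yl]prop-2-en-1-yl]oxy}dimethylsilane | COc1cc([C@@H]2Oc3c(OC)cc(/C=C/CO[Si](C)(C)C(C)(C)C)cc3[C@H]2CO[Si](C(C)C)(C(C)C)C(C)C)cc(OC)c1OC | intermediate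
14 | (2E)-3-[(2R,3S)-3-(hydroxymethyl)-7-methoxy-2-(3,4,5-trimethoxyphenyl)-2,3-dihydro-1-benzofuran-5-yl]prop-2-en-1-ol, i.e. (-)-(7R,8S,7'E)-3,4,5,5'-tetramethoxy-4',7-epoxy-8,3'-neolign-7'-ene-9,9'-diol | COc1cc([C@@H]2Oc3c(OC)cc(/C=C/CO)cc3[C@H]2CO)cc(OC)c1OC | target

**Totals**
Total step count: 6. Longest linear sequence: 5 (steps 1, 2, 4, 5, 6); step 3 is the convergent branch.

**Three steps most likely to fail**

Step 5 (thermal cycloaddition). The pyridazine in 11 carries two donor oxygens, so the cycloaddition may be slow, and at 220 °C the benzylic heteroaryl ether may eliminate or ionise, which would cost material or scramble C7. The fallback runs the cycloaddition on a more electron-poor 6-chloropyridazine and attaches the side chain afterwards. It sets out from 6 and comes back at 13.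
- Bought 6-chloro-4-methoxypyridazin-3-amine (COc1cc(Cl)nnc1N) is diazotised with NaNO2 in HF·pyridine to give 6-chloro-3-fluoro-4-methoxypyridazine F1.
- The sodium alkoxide of 6 (NaN(SiMe3)2, THF, −40 to 0 °C) displaces fluoride at C3 in preference to chloride at C6. This gives 6-chloro-4-methoxy-3-{[(1R,2S)-3-[(triisopropylsilyl)oxy]-1-(3,4,5-trimethoxyphenyl)-2-[(trimethylsilyl)ethynyl]propyl]oxy}pyridazine F2.
- K2CO3 in MeOH gives the terminal alkyne 6-chloro-3-{[(1R,2S)-2-ethynyl-3-[(triisopropylsilyl)oxy]-1-(3,4,5-trimethoxyphenyl)propyl]oxy}-4-methoxypyridazine F3.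
- Thermolysis at 170–190 °C, with loss of N2, gives (2R,3S)-5-chloro-7-methoxy-3-{[(triisopropylsilyl)oxy]methyl}-2-(3,4,5-trimethoxyphenyl)-2,3-dihydro-1-benzofuran F4.
- Suzuki coupling of F4 with 8 (Pd(OAc)2, SPhos, K3PO4, toluene/H2O, 90 °C) returns to 13.

Step 3 (site selectivity between two C–Cl bonds). Coupling at C3, or double coupling, would give the wrong or an inseparable pyridazine; a wrong isomer would end as the 6-methoxy benzofuran. The fallback replaces selectivity between two chlorides by chemoselectivity between iodide and chloride, on a compound whose regiochemistry is proven first. It sets out from 7 and comes back at 9.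
- Ammonolysis of 7 (aq. NH3, 120 °C, sealed) is expected to enter mainly at C6. The two possible amines are separable, so the structure of 6-chloro-5-methoxypyridazin-3-amine F5 is secured before going on.
- Non-aqueous Sandmeyer iodination (tert-butyl nitrite, I2, CuI, MeCN, 60 °C) gives 3-chloro-6-iodo-4-methoxypyridazine F6.
- Suzuki coupling with 8 at the C–I bond (Pd(PPh3)4, Na2CO3, dioxane/H2O, rt to 40 °C) gives 9.

Step 4 (SNAr by a hindered secondary alkoxide next to a methoxy group). The reaction may stall, or the strong base may cause silyl migration or propargyl–allenyl isomerisation. The fallback replaces addition–elimination by a palladium-catalysed C–O cross-coupling under a weak base. It sets out from 6 and 9 and comes back at 10, which is desilylated to 11 as in step 4.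
- Conditions: [Pd(allyl)Cl]2, RockPhos, Cs2CO3, toluene, 90 °C.
- The silyl-capped alkyne of 6 cannot enter Sonogashira-type side reactions.
- This fallback makes no compound beyond the list: none F0.

**Further compounds**
F1 | step 5 | 6-chloro-3-fluoro-4-methoxypyridazine | COc1cc(Cl)nnc1F
F2 | step 5 | 6-chloro-4-methoxy-3-{[(1R,2S)-3-[(triisopropylsilyl)oxy]-1-(3,4,5-trimethoxyphenyl)-2-[(trimethylsilyl)ethynyl]propyl]oxy}pyridazine | COc1cc([C@H](Oc2nnc(Cl)cc2OC)[C@H](CO[Si](C(C)C)(C(C)C)C(C)C)C#C[Si](C)(C)C)cc(OC)c1OC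
F3 | step 5 | 6-chloro-3-{[(1R,2S)-2-ethynyl-3-[(triisopropylsilyl)oxy]-1-(3,4,5-trimethoxyphenyl)propyl]oxy}-4-methoxypyridazine | COc1cc([C@H](Oc2nnc(Cl)cc2OC)[C@H](CO[Si](C(C)C)(C(C)C)C(C)C)C#C)cc(OC)c1OC
F4 | step 5 | (2R,3S)-5-chloro-7-methoxy-3-{[(triisopropylsilyl)oxy]methyl}-2-(3,4,5-trimethoxyphenyl)-2,3-dihydro-1-benzofuran | COc1cc([C@@H]2Oc3c(OC)cc(Cl)cc3[C@H]2CO[Si](C(C)C)(C(C)C)C(C)C)cc(OC)c1OC
F5 | step 3 | 6-chloro-5-methoxypyridazin-3-amine | COc1cc(N)nnc1Cl
F6 | step 3 | 3-chloro-6-iodo-4-methoxypyridazine | COc1cc(I)nnc1Cl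
F0 | step 4 | none | none
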